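- At early times the red flask has little in chains, 2.2% at 4.00 min, while its free monomer is still being dosed over 12 min.

| flask | free monomer | initiator | remark | time |
|---|---|---|---|---|
| red | 2.6 M (fed, over 12 min) | 0.21 mol% | the very flask that is asked about, followed so far; the fed solution adds 0.25 times the starting volume |  |
| amber | 2.6 M (fed, over 12 min) | 0.1 mol% | run made earlier; the fed solution adds 0.25 times the starting volume |  |
| flask | 2.6 M (fed, over 12 min) | 0.21 mol% | the fed solution adds 0.25 times the starting volume | 40 min |

| run | time / min | monomer in chains / % | free monomer / % |
|---|---|---|---|
| red | 2.00 | 1.5 | 16.9 |
| red | 4.00 | 2.2 | 29.9 |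
| red | 6.00 | 4.2 | 45.9 |
| red | 8.00 | 10.0 | 58.3 |
| red | 10.0 | 14.2 | 66.6 |
| red | 12.0 | 23.8 | 73.4 |
| amber | 2.50 | 0 | 21.1 |
| amber | 5.00 | 1.4 | 41.3 |
| amber | 8.00 | 4.2 | 62.1 |
| amber | 10.0 | 8.1 | 72.5 |
| amber | 12.0 | 14.9 | 87.2 |
| amber | 15.0 | 21.5 | 80.1 |

(each reading ± 1 percentage point)

- charges are per starting volume, the dose included; the dosed solution carries all of it
- the average divides the monomer in chains by the number of chains begun, living and dead together
- the earlier runs do not show the number of chains; that part of a forecast is a guess
- percentages count the whole charge, also what has not yet gone in

- average number of monomer units in a chain (chains begun, living or dead) at 40 min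
- part of the free monomer that has reacted at 40 min

- The two runs seem to disagree. At 12.0 min red has 23.8% in chains, and amber at 12.0 min has less, 14.9%. Yet amber holds 149 monomer units per initiator charged, more than red's 113.
- I divide the monomer in chains by the chains begun, two accumulated amounts, and get units per chain begun, the degree of polymerization. The slower amber run can lead in a count per initiator charged, since red carries twice its loading of initiator.
- For red, one over the loading gives 476. This is the full-use length, the units per chain once each initiator has begun a chain and the free monomer has reacted to the end.
- The length at any later time is the full-use length times the share reacted, if each initiator has begun a chain by then, which the readings cannot show. With the forecast's 85%, I reckon 405.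
- The forecast says 500, higher than my figure, and adds that “this part is poorly constrained”.
- The flask gives 418 units per chain, with 86.9% of the free monomer reacted.

    free monomer + initiator → living end + monomer in chains (k = 0.00483 L mol⁻¹ s⁻¹)
    free monomer + living end → monomer in chains + living end, rate k2*[living end]*[free monomer] (k = 0.241 L mol⁻¹ s⁻¹)
    initiator + monomer in chains → spent initiator (k = 5.74 × 10⁻⁴ L mol⁻¹ s⁻¹)

- At 40.0 min the initiator in this flask stands at 0% of its charge. The full-use length times the share reacted gives 414, beside the 418 found. The same charges read at 25 min have 66.6% reacted, so the product is 317, and that neighbour flask shows 321.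

The numbers in the tables stem from a simulated flask on assumed constants, and the scatter is random.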